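We decide to freeze the catalyst: we take its amount as steady through a run and read each new flask from the earlier run nearest to it in substrate charge, the partner charge being the same in all of them.

| setting | green | teal | grey | spring | dusk |
|---|---|---|---|---|---|
| substrate | 0.055 M | 0.10 M | 0.20 M | 0.20 M | 0.050 M |
| partner | 0.24 M | 0.24 M | 0.24 M | 0.240 M | 0.240 M |
| free catalyst | 2 mM | 2 mM | 1.5 mM | 2.0 mM | 1.2 mM |
| remark | run made earlier | run made earlier | run made earlier |  |  |
| time |  |  |  | 20 h | 20 h |

| run | time / h | product / % |
|---|---|---|
| green | 4.00 | 36 |
| green | 8.00 | 60 |
| green | 12.0 | 74 |
| green | 15.0 | 81 |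
| green | 20.0 | 91 |
| teal | 1.50 | 15 |
| teal | 3.00 | 26 |
| teal | 6.00 | 44 |
| teal | 10.0 | 63 |
| teal | 20.0 | 88 |
| grey | 1.50 | 11 |
| grey | 3.00 | 15 |
| grey | 6.00 | 31 |
| grey | 10.0 | 49 |
| grey | 20.0 | 78 |

(standard deviation of a reading: 2 percentage points)

1. the flask that ends with the higher amount of product, in percent of the substrate charged, or "neither" when 2 percentage points or less lies between them (spring / dusk / neither)
2. final product, as a percentage of the substrate charged, in spring
3. final product, as a percentage of the substrate charged, in dusk

- the numbers in the tables scatter with a standard deviation of 2 percentage points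

Grey has spring's substrate and partner charges, and its last reading gives 13.2 h at 1.5 mM of free catalyst. This is the substrate life, the time in which the fraction of substrate left falls by a factor e under pseudo-first-order decay. Two times then compare, this life and the run's 20 h. We assume that the life scales inversely with catalyst, as in a Selwyn test, where product depends on catalyst times time.

The same reading of green gives 8.31 h at 2 mM, which is shorter than spring's life below, so we do not pool lives from different substrate loads. Green's load is the nearest to dusk's, so we scale dusk from green.

spring: life = 9.91 h, run/life = 2.02, fraction left = 0.133, product 86.7%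

dusk: life = 13.8 h, run/life = 1.45, fraction left = 0.235, product 76.4%

Dusk's life is longer than spring's, so we expect spring to end higher, by 10 points, well beyond the margin of 2 points.

The forecast says spring, with 85% and 79%, its dusk figure standing above ours: “I lean toward spring, though the call is not secure”.

Spring ends at 85.2% and dusk at 75.4%.

substrate + free catalyst → catalyst intermediate A (k = 62.0 /M/h); partner + catalyst intermediate A ⇌ catalyst intermediate B (K = 2.00 /M, k = 160 /M/h); catalyst intermediate B ⇌ catalyst intermediate C (K = 0.670, k = 2100 /h); catalyst intermediate C ⇌ released group + catalyst intermediate D (K = 4.00 M, k = 2500 /h); catalyst intermediate D → free catalyst + product (k = 1000 /h); free catalyst → spent catalyst (k = 4.90 × 10⁻⁴ /h); crystals ⇌ released group, rate k7*(cs7 - [released group]) while solid is left; crystals form when [released group] > cs7 (solubility = 5.00 mM, k = 17.0 /h) Dusk's answer moves by 5 points when its free catalyst goes up to 1.39 mM. Grey's life, carried to a flask like spring but with 0.0050 M of free catalyst, becomes 3.96 h, which reckons 99.4% product, and that flask gives 99.5%.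

(The numbers in the tables were computed for substances that don't exist.)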